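## Retrosynthetic overview

1. Target 23 ⇒ dienyl acrylic acid 21. The last step forms the lactone O–C6 bond and the C3–OAc bond in one 1,4-oxidation of a diene. The enabling feature is the but-2-ene-1,4-diyl diester unit C3(OAc)–C4(Me)=C5–C6(O) in the ten-membered ring, which is the adduct of two oxygens to a C3=C4–C5=C6 diene; C12 sits on C7 through C11, so O–C6 closure gives the five-membered ring O–C12–C11–C7–C6.
2. 21 ⇒ ketone 14. C9 and C10 are set together by one reagent-controlled hydrogenation with dynamic kinetic resolution, followed by angelate installation and adjustment of C12 to the acid.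
3. 14 ⇒ cyclohexenol 11. An anionic oxy-Cope ring expansion (cleave C4–C9, form C1–C2) builds the ten-membered carbocycle and its (3Z,5Z)-diene.
4. 11 ⇒ (S)-carvone 1 (C4–C9, C11–C13, C15 and the C7 stereocentre) + vinyl cation equivalent 6 (C2, C3) + isopropenylmagnesium bromide 10 (C1, C10, C14); angelic acid 16 is the last building block.
5. Ring order: cyclohexene (from carvone) → ten-membered carbocycle (step 7) → γ-lactone (step 13).

Key step: step 13

Remark on the chemistry: positions are given in germacrane numbering of the target (ring C1–C10, acrylate C11–C13, C14 on C10, C15 on C4). C7 keeps its geometry from carvone throughout; its CIP label is (R) in 8–21 and becomes (S) in 23 only because C6 gains an oxygen.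

## Route

Step 1
Reactants: 1 (S)-(+)-carvone
Product: 2 10-chlorocarvone [(5S)-5-(3-chloroprop-1-en-2-yl)-2-methylcyclohex-2-en-1-one]
Conditions: Ca(OCl)2, CO2 (dry ice), CH2Cl2/H2O, 0 °C
Reagents that add atoms: calcium hypochlorite, [Ca+2].[O-]Cl.[O-]Cl
Why: Ene-type allylic chlorination by HOCl formed in the flask should attack only the electron-rich 1,1-disubstituted isopropenyl alkene (the enone alkene is deactivated) and shift it to the 2-(chloromethyl)vinyl group, leaving the C7 stereocentre untouched.

Step 2
Reactants: 2 10-chlorocarvone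
Product: 4 10-hydroxycarvone [(5S)-5-(3-hydroxyprop-1-en-2-yl)-2-methylcyclohex-2-en-1-one], via allylic acetate 3 (not isolated)
Conditions: KOAc, n-Bu4NI (cat.), DMF, 60 °C; then MeOH, K2CO3 (cat.), 20 °C
Reagents that add atoms: potassium acetate, CC(=O)[O-].[K+]
Why: SN2 displacement of the primary allylic chloride by acetate followed by base-catalysed transesterification with methanol should free the C12 alcohol under conditions too mild to disturb the enone.

Step 3
Reactants: 4 10-hydroxycarvone
Product: 5 10-(tert-butyldimethylsilyloxy)carvone [(5S)-5-[3-(tert-butyldimethylsilyloxy)prop-1-en-2-yl]-2-methylcyclohex-2-en-1-one]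
Conditions: TBSCl, imidazole, DMF, 20 °C
Reagents that add atoms: tert-butyldimethylsilyl chloride, CC(C)(C)[Si](C)(C)Cl
Why: Standard silylation of a primary alcohol gives an ether that should survive the strong bases, the Grignard reagent and the hydrogenation that follow.

Step 4
Reactants: 5 10-(tert-butyldimethylsilyloxy)carvone; 6 phenyl vinyl sulfoxide
Product: 8 (2S,5R)-2-methyl-2-[2-(phenylsulfinyl)ethyl]-5-[3-(tert-butyldimethylsilyloxy)prop-1-en-2-yl]cyclohex-3-en-1-one (both sulfoxide epimers), via potassium dienolate 7 (not isolated)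
Conditions: KOtBu (1.1 equiv), t-BuOH/THF, 0 °C; then 6, 0 to 40 °C; AcOH
Reagents that add atoms: none
Why: Michael addition of the thermodynamic extended dienolate through its α-carbon (C4) to the vinyl sulfoxide, a vinyl cation equivalent, should give the deconjugated ketone with the C4 quaternary centre, the electrophile entering anti to the C7 side chain; this centre is destroyed later and serves only to steer the ring expansion.

Step 5
Reactants: 8 sulfoxide Michael adduct
Product: 9 (2S,5R)-2-ethenyl-2-methyl-5-[3-(tert-butyldimethylsilyloxy)prop-1-en-2-yl]cyclohex-3-en-1-one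
Conditions: toluene, CaCO3, 110 °C
Reagents that add atoms: none
Why: Thermal syn-elimination of the sulfoxide (sulfoxide pyrolysis) can only take a hydrogen from the CH2 next to the quaternary carbon and should therefore unmask the vinyl group without touching a stereocentre.

Step 6
Reactants: 9 vinyl ketone; 10 isopropenylmagnesium bromide
Product: 11 (1R,2S,5R)-2-ethenyl-2-methyl-1-(prop-1-en-2-yl)-5-[3-(tert-butyldimethylsilyloxy)prop-1-en-2-yl]cyclohex-3-en-1-ol
Conditions: THF, −78 to 0 °C; then H2O
Reagents that add atoms: none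
Why: Grignard 1,2-addition, in which the half-chair with the C7 side chain pseudo-equatorial carries the C4 methyl pseudo-axial, so the nucleophile should enter axially on the opposite face (the face of the vinyl group) and set C9 with the two alkenyl groups cis and the hydroxyl cis to the C4 methyl; minor isomers would be removed by chromatography.

Step 7
Reactants: 11 dialkenyl cyclohexenol
Product: 14 (3Z,5Z,7R)-12-(tert-butyldimethylsilyloxy)germacra-3,5,11(13)-trien-9-one (both C10 epimers), via potassium alkoxide 12 (not isolated), via potassium enolate 13 (not isolated)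
Conditions: KH, 18-crown-6, THF, 0 to 20 °C; then AcOH, −78 °C
Reagents that add atoms: none
Why: Anionic oxy-Cope rearrangement (cleaving C4–C9 and forming C1–C2) should expand the ring by four atoms through the chair open to the cis-dialkenyl alkoxide with the C7 side chain equatorial, which places C5 axial and so gives the (3Z)-alkene beside the (5Z)-alkene inherited from the six-membered ring; protonation gives the ketone, whose C10 centre is deliberately left labile.

Step 8
Reactants: 14 ten-membered trienone
Product: 15 (3Z,5Z,7R,9S,10R)-12-(tert-butyldimethylsilyloxy)germacra-3,5,11(13)-trien-9-ol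
Conditions: H2 (8 atm), RuCl2[(R)-BINAP][(S,S)-DPEN] (1 mol %), KOtBu (5 mol %), i-PrOH, 25 °C
Reagents that add atoms: none
Why: Noyori asymmetric hydrogenation with dynamic kinetic resolution, in which the base equilibrates C10 while the chiral ruthenium hydride reduces only the C=O group, should deliver hydride to the face that gives (9S) and, as with 2-alkylcycloalkanones (the catalyst antipode is chosen by that analogy), consume the epimer that leads to the cis 9-OH/10-Me pair, so that both C10 epimers funnel into (9S,10R).

Step 9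
Reactants: 15 trienol; 16 angelic acid
Product: 18 (3Z,5Z,7R,9S,10R)-12-(tert-butyldimethylsilyloxy)germacra-3,5,11(13)-trien-9-yl angelate, via mixed anhydride 17 (not isolated)
Conditions: 16, 2,4,6-trichlorobenzoyl chloride, Et3N, toluene, 20 °C; then 15, 80 °C
Reagents that add atoms: none
Why: Yamaguchi-type esterification through the mixed anhydride should acylate the secondary alcohol with retention at C9 and, run without DMAP, avoid isomerisation of the (Z)-angelate to the tiglate.

Step 10
Reactants: 18 silyl ether angelate
Product: 19 (3Z,5Z,7R,9S,10R)-12-hydroxygermacra-3,5,11(13)-trien-9-yl angelate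
Conditions: HF·pyridine, pyridine, THF, 0 to 20 °C
Reagents that add atoms: none
Why: Fluoride-mediated cleavage of the primary silyl ether under buffered conditions should leave the angelate and the diene untouched.

Step 11
Reactants: 19 allylic alcohol
Product: 20 (3Z,5Z,7R,9S,10R)-12-oxogermacra-3,5,11(13)-trien-9-yl angelate
Conditions: MnO2, CH2Cl2, 20 °C
Reagents that add atoms: none
Why: MnO2 oxidises allylic alcohols selectively and should give the 2-substituted acrolein under neutral conditions that do not epimerise C7.

Step 12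
Reactants: 20 enal
Product: 21 (3Z,5Z,7R,9S,10R)-9-angeloyloxygermacra-3,5,11(13)-trien-12-oic acid
Conditions: NaClO2, NaH2PO4, 2-methyl-2-butene, t-BuOH/H2O, 0 to 20 °C
Reagents that add atoms: sodium chlorite, [Na+].[O-]Cl=O
Why: Pinnick oxidation should convert the enal into the acrylic acid while the alkene scavenger protects the diene from hypochlorite.

Step 13
Reactants: 21 dienyl acrylic acid
Product: 23 CNP0173235.1 [(3S,4Z,6R,7S,9S,10R)-3-acetoxy-9-angeloyloxygermacra-4,11(13)-dien-12,6-olide], via allylpalladium acetate adduct 22 (not isolated)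
Conditions: Pd(OAc)2 (10 mol %), p-benzoquinone (2 equiv), acetone/AcOH 4:1, 20 °C, no chloride
Reagents that add atoms: acetic acid, CC(=O)O
Why: Divalent palladium binds the (5Z)-alkene of the diene and the C12 carboxylate adds to C6 on the face opposite to the metal, closing the γ-lactone (O, C12, C11, C7, C6) in the 5-exo-trig mode and leaving an allylpalladium unit over C3–C5 (22, drawn as its C5 σ-form); acetate then migrates from palladium to C3 on the metal's own face, and benzoquinone reoxidises the zerovalent palladium released. The closest known reaction type is the palladium-catalysed intramolecular 1,4-acyloxylactonisation of conjugated dienes carrying a carboxylic acid, run without chloride so that the second oxygen is delivered cis to the metal. C6 is controlled by C7: allylic 1,3-strain across the (Z)-C5=C6 bond holds H7 in the diene plane, so the acrylate arm can reach only one face of C6 and the trans-fused (6R) lactone should result. C3 is controlled by the mechanism: carboxylate anti and acetate syn to palladium on the U-shaped allyl unit that the (3Z,5Z)-diene gives puts the two oxygens on opposite faces, which is (3S) once C6 is (6R), and the same anti,anti-allyl geometry, reinforced by the C4 methyl group, fixes the new C4=C5 bond as Z. The step needs regioselectivity (carboxylate at C6 not C5, acetate at C3 not C5) and chemoselectivity for the diene; the first is secured by ring size (five against six) and by attack at the allyl terminus remote from the new acyloxy carbon, the second by the electron-poor character of the acrylate and angelate alkenes.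

## Compound list

1 | (S)-(+)-carvone | CC1=CC[C@@H](CC1=O)C(C)=C | starting material
2 | 10-chlorocarvone | CC1=CC[C@@H](CC1=O)C(=C)CCl | intermediate
3 | 10-acetoxycarvone (not isolated) | CC1=CC[C@@H](CC1=O)C(=C)COC(C)=O | intermediate
4 | 10-hydroxycarvone | CC1=CC[C@@H](CC1=O)C(=C)CO | intermediate
5 | 10-(tert-butyldimethylsilyloxy)carvone | CC1=CC[C@@H](CC1=O)C(=C)CO[Si](C)(C)C(C)(C)C | intermediate
6 | phenyl vinyl sulfoxide | C=CS(=O)c1ccccc1 | starting material
7 | potassium extended dienolate of 5 (not isolated) | [K+].[O-]C1=C(C)C=C[C@@H](C1)C(=C)CO[Si](C)(C)C(C)(C)C | intermediate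
8 | (2S,5R)-2-methyl-2-[2-(phenylsulfinyl)ethyl]-5-[3-(tert-butyldimethylsilyloxy)prop-1-en-2-yl]cyclohex-3-en-1-one, both sulfoxide epimers | CC(C)(C)[Si](C)(C)OCC(=C)[C@H]1C=C[C@](C)(CCS(=O)c2ccccc2)C(=O)C1 | intermediate
9 | (2S,5R)-2-ethenyl-2-methyl-5-[3-(tert-butyldimethylsilyloxy)prop-1-en-2-yl]cyclohex-3-en-1-one | CC(C)(C)[Si](C)(C)OCC(=C)[C@H]1C=C[C@](C)(C=C)C(=O)C1 | intermediate
10 | isopropenylmagnesium bromide | C=C(C)[Mg]Br | starting material
11 | (1R,2S,5R)-2-ethenyl-2-methyl-1-(prop-1-en-2-yl)-5-[3-(tert-butyldimethylsilyloxy)prop-1-en-2-yl]cyclohex-3-en-1-ol | CC(C)(C)[Si](C)(C)OCC(=C)[C@H]1C=C[C@](C)(C=C)[C@](O)(C(C)=C)C1 | intermediate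
12 | potassium alkoxide of 11 (not isolated) | [K+].CC(C)(C)[Si](C)(C)OCC(=C)[C@H]1C=C[C@](C)(C=C)[C@]([O-])(C(C)=C)C1 | intermediate
13 | potassium enolate of 14, (3Z,5Z) diene with C8 trans to C1 across C9=C10 (not isolated) | [K+].[O-]/C1=C(/C)CC/C=C(/C)\C=C/[C@H](C(=C)CO[Si](C)(C)C(C)(C)C)C1 | intermediate
14 | (3Z,5Z,7R)-12-(tert-butyldimethylsilyloxy)germacra-3,5,11(13)-trien-9-one, both C10 epimers | O=C1C(C)CC/C=C(/C)\C=C/[C@H](C(=C)CO[Si](C)(C)C(C)(C)C)C1 | intermediate
15 | (3Z,5Z,7R,9S,10R)-12-(tert-butyldimethylsilyloxy)germacra-3,5,11(13)-trien-9-ol | O[C@@H]1[C@H](C)CC/C=C(/C)\C=C/[C@H](C(=C)CO[Si](C)(C)C(C)(C)C)C1 | intermediate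
16 | angelic acid, (Z)-2-methylbut-2-enoic acid | C/C=C(/C)C(=O)O | starting material
17 | angelic 2,4,6-trichlorobenzoic mixed anhydride (not isolated) | C/C=C(/C)C(=O)OC(=O)c1c(Cl)cc(Cl)cc1Cl | intermediate
18 | (3Z,5Z,7R,9S,10R)-12-(tert-butyldimethylsilyloxy)germacra-3,5,11(13)-trien-9-yl angelate | C/C=C(/C)C(=O)O[C@@H]1[C@H](C)CC/C=C(/C)\C=C/[C@H](C(=C)CO[Si](C)(C)C(C)(C)C)C1 | intermediate
19 | (3Z,5Z,7R,9S,10R)-12-hydroxygermacra-3,5,11(13)-trien-9-yl angelate | C/C=C(/C)C(=O)O[C@@H]1[C@H](C)CC/C=C(/C)\C=C/[C@H](C(=C)CO)C1 | intermediate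
20 | (3Z,5Z,7R,9S,10R)-12-oxogermacra-3,5,11(13)-trien-9-yl angelate | C/C=C(/C)C(=O)O[C@@H]1[C@H](C)CC/C=C(/C)\C=C/[C@H](C(=C)C=O)C1 | intermediate
21 | (3Z,5Z,7R,9S,10R)-9-angeloyloxygermacra-3,5,11(13)-trien-12-oic acid | C/C=C(/C)C(=O)O[C@@H]1[C@H](C)CC/C=C(/C)\C=C/[C@H](C(=C)C(=O)O)C1 | intermediate
22 | allylpalladium acetate adduct, lactone closed, Pd on C5 anti to the new C6–O bond, (3Z)-alkene intact (not isolated) | C=C1C(=O)O[C@@H]2[C@@H]([Pd]OC(C)=O)/C(C)=C\CC[C@@H](C)[C@@H](OC(=O)/C(C)=C\C)C[C@@H]12 | intermediate
23 | CNP0173235.1, (3S,4Z,6R,7S,9S,10R)-3-acetoxy-9-angeloyloxygermacra-4,11(13)-dien-12,6-olide | C=C1C(=O)O[C@@H]2/C=C(/C)[C@@H](OC(C)=O)CC[C@@H](C)[C@@H](OC(=O)/C(C)=C\C)C[C@@H]12 | target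

## Step count and risks

Total step count: 13. Longest linear sequence: 13 steps, from (S)-carvone 1 to 23.

Steps most likely to fail:

1. Step 13. Transfer of acetate from palladium to C3 may be slow compared with syn/anti isomerisation of the allyl complex or with attack of acetate from outside. Either would erode the C3 configuration and the Z geometry of the new C4=C5 bond. Fallback, from 21: the same Pd(OAc)2/benzoquinone system with LiCl (2 equiv) performs the known 1,4-chlorolactonisation, in which chloride traps the allyl complex quickly from the face anti to the metal, to give the (3R)-3-chloro-9-angeloyloxygermacra-4,11(13)-dien-12,6-olide F1. SN2 displacement of the allylic chloride with CsOAc in DMF then inverts C3, and the route comes back at 23.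

2. Step 7. The alkoxide may rearrange through the alternative chair (C8 axial) or fragment to an enone and a pentadienyl anion that recombine, so that the (3E) geometry forms instead of, or beside, the (3Z) geometry. Fallback, from 11: the (3E,5Z,7R)-12-(tert-butyldimethylsilyloxy)germacra-3,5,11(13)-trien-9-one F2 that such a course gives is separated and kept. Steps 8 to 12 applied to it should give the (9S,10R)-alcohol F3, its angelate F4, the primary alcohol F5, the aldehyde F6 and the acid F7. F7 is cyclised with the chloride-catalysed variant of the key reaction (Pd(OAc)2, benzoquinone, LiOAc, LiCl 0.2 equiv), in which acetate attacks C3 from outside, anti to the metal. On the (3E,5Z)-diene this anti/anti mode leads to the same (3S,4Z,6R) arrangement, so the route comes back at 23.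

3. Step 8. The facial preference of the catalyst may be overridden by the conformation of the ten-membered ring, or C10 may epimerise more slowly than the ketone is reduced, giving mixtures at C9 and C10. Fallback, from 14: equilibration of C10 with DBU and chromatographic separation gives the (3Z,5Z,7R,10R)-12-(tert-butyldimethylsilyloxy)germacra-3,5,11(13)-trien-9-one F8, the 10S epimer being returned to the equilibration. Reduction with LiBH(s-Bu)3 in THF at −78 °C then relies on substrate control (hydride anti to the α-methyl group, Felkin-type), and the route comes back at 15.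

## Further compounds

F1 | step 13 | (3R,4Z,6R,7S,9S,10R)-3-chloro-9-angeloyloxygermacra-4,11(13)-dien-12,6-olide | C=C1C(=O)O[C@@H]2/C=C(/C)[C@H](Cl)CC[C@@H](C)[C@@H](OC(=O)/C(C)=C\C)C[C@@H]12
F2 | step 7 | (3E,5Z,7R)-12-(tert-butyldimethylsilyloxy)germacra-3,5,11(13)-trien-9-one, both C10 epimers | O=C1C(C)CC/C=C(\C)/C=C\[C@H](C(=C)CO[Si](C)(C)C(C)(C)C)C1
F3 | step 7 | (3E,5Z,7R,9S,10R)-12-(tert-butyldimethylsilyloxy)germacra-3,5,11(13)-trien-9-ol | O[C@@H]1[C@H](C)CC/C=C(\C)/C=C\[C@H](C(=C)CO[Si](C)(C)C(C)(C)C)C1
F4 | step 7 | (3E,5Z,7R,9S,10R)-12-(tert-butyldimethylsilyloxy)germacra-3,5,11(13)-trien-9-yl angelate | C/C=C(/C)C(=O)O[C@@H]1[C@H](C)CC/C=C(\C)/C=C\[C@H](C(=C)CO[Si](C)(C)C(C)(C)C)C1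
F5 | step 7 | (3E,5Z,7R,9S,10R)-12-hydroxygermacra-3,5,11(13)-trien-9-yl angelate | C/C=C(/C)C(=O)O[C@@H]1[C@H](C)CC/C=C(\C)/C=C\[C@H](C(=C)CO)C1
F6 | step 7 | (3E,5Z,7R,9S,10R)-12-oxogermacra-3,5,11(13)-trien-9-yl angelate | C/C=C(/C)C(=O)O[C@@H]1[C@H](C)CC/C=C(\C)/C=C\[C@H](C(=C)C=O)C1
F7 | step 7 | (3E,5Z,7R,9S,10R)-9-angeloyloxygermacra-3,5,11(13)-trien-12-oic acid | C/C=C(/C)C(=O)O[C@@H]1[C@H](C)CC/C=C(\C)/C=C\[C@H](C(=C)C(=O)O)C1
F8 | step 8 | (3Z,5Z,7R,10R)-12-(tert-butyldimethylsilyloxy)germacra-3,5,11(13)-trien-9-one | O=C1[C@H](C)CC/C=C(/C)\C=C/[C@H](C(=C)CO[Si](C)(C)C(C)(C)C)C1
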